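The runs were generated by integration for substances that don't exist, and the scatter is random.

If the balance of G is written for a flask of this kind, what enters through the gas stands on one side, and on the other stands what leaves, of which the readings below show the part that goes into E and L.

in all of them: Q 8.4 mM (held)

| charge | J | D | remark | time |
|---|---|---|---|---|
| theta | 0.13 M | 0.13 M | run made earlier |  |
| epsilon | 0.29 M | 0.29 M | run made earlier |  |
| flask | 0.19 M | 0.19 M |  | 15 min |

| run | time / min | E / % | L / % |
|---|---|---|---|
| theta | 0.667 | 6.2 | 1.3 |
| theta | 1.33 | 11.6 | 3.0 |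
| theta | 2.50 | 17.6 | 6.6 |
| theta | 5.00 | 25.7 | 15.3 |
| theta | 10.0 | 36.0 | 28.7 |
| epsilon | 0.667 | 5.9 | 0.8 |
| epsilon | 1.33 | 10.1 | 2.7 |
| epsilon | 2.50 | 15.7 | 6.2 |
| epsilon | 5.00 | 23.6 | 14.5 |
| epsilon | 10.0 | 34.8 | 26.8 |

(standard deviation of a reading: 0.3 percentage points)

- G is single-handed; J and D are mirror images of each other, charged as a racemate, each of them at the stated concentration
- at the start none of Q is in solution
- what has gone into Z counts as reacted
- an excess is the difference of the two amounts in percent of their sum
- an excess is below zero if the other one leads
- the handed part of G does not stay in what it makes, so the products of the two hands are mirror images too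

* excess of E over L in the product at 50 s
* excess of E over L in the product at 15 min
* part of the J and D charged together that has reacted at 15 min

Taking one G for each E or L, the last row of the theta run holds 0.168 M of product, 20.0 times the saturation level of 8.4 mM, so G was supplied throughout the run rather than by one filling. Between the last two rows, E and L together gain 24 percentage points in the theta run and 23 points in the epsilon run, although the epsilon charge is 2.23 times the theta charge. The flow of G into product therefore rose with the charge, and both runs behave as pseudo-first-order in substrate. Pooling those rows gives 0.0990 min⁻¹ for the product clock, the first-order constant at which the part of the charge not yet in E or L shrinks. From the pooled 36.9% at 10.0 min, this clock leaves 22.5% at 15 min in the new flask, whose charge lies between the two. My reckoning therefore puts 77.5% in E and L, and the reacted part stands higher by whatever Z holds.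

The forecast gave 66% (60% to 72%), 6.5% (3% to 10%) and 80% (76% to 84%), reading the kinetics as “about first order in substrate”.

    G + D → L (k = 0.0690 L mol⁻¹ s⁻¹)
    E ⇌ L (k = 0.00380 s⁻¹)
    2 G → X (k = 0.960 L mol⁻¹ s⁻¹)
    D ⇌ Z (K = 0.560, k = 0.00720 s⁻¹)
    J ⇌ Z (K = 0.560, k = 0.00720 s⁻¹)
    Q ⇌ G, rate k6*(csat - [G]) (kL = 0.430 s⁻¹)
    G + J → E (k = 0.650 L mol⁻¹ s⁻¹)

The flask gives 65.7% at 50 s, then 5.50% and 83.0% at 15 min. Of that reacted part, E and L together hold 77.9% and Z holds 5.08%. At 7.50 min, J, D and Z together stand at 46.7%, and 0.0990 min⁻¹ carries this to 22.2% at 15.0 min, where the flask holds 22.1%.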